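**Retrosynthetic overview**
1. Target 27 ⇒ meso bisphenol core 17 + 2 × (R)-keto tosylate 25: two aryl ether C–O bonds by SN2 with inversion, then chelation-controlled reduction of both ketones sets C1 of each arm.
2. Core 17 ⇒ 1,4-diol 14 (BF3 ring closure with benzylic equilibration; the oxolane ring is formed second) ⇒ lactol 10 + aryl Grignard 13.
3. Lactol 10 ⇒ all-cis γ-lactone 9 ⇒ α-methylene lactone 8 (hydrogenation sets the cis-dimethyl pair).
4. Key C–C bond: 8 ⇒ aldehyde 5 + allyl bromide 4 by zinc-mediated carbonyl allylation with lactonisation (the γ-lactone ring is formed first); 4 comes from acetaldehyde and ethyl acrylate.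
5. Tosylate 25 ⇐ methyl (R)-lactate 18 + 4-bromoveratrole 21.

Assumption: intermediates 3, 7–10, 14 and 15 are racemic or epimer mixtures (one enantiomer drawn), which is harmless because the oxolane core 16/17 is meso and all absolute configuration of 27 comes from methyl (R)-lactate; the two-fold reactions at the equivalent ends of 16, 17 and 26 are single operations run to completion and their half-converted forms are not numbered separately.

**Route**

Step 1
Reactants: 1 acetaldehyde; 2 ethyl acrylate
Product: 3 ethyl 3-hydroxy-2-methylidenebutanoate (racemic)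
Conditions: DABCO (0.15 equiv), neat, sealed flask, rt, 7 d
Reagents that add atoms: none
Why: Morita–Baylis–Hillman reaction, in which the DABCO–acrylate zwitterion adds to the aldehyde; the carbinol stereocentre is destroyed in step 2.

Step 2
Reactants: 3 ethyl 3-hydroxy-2-methylidenebutanoate
Product: 4 ethyl (2Z)-2-(bromomethyl)but-2-enoate
Conditions: 48% aq. HBr, conc. H2SO4, 0 °C → rt
Reagents that add atoms: hydrogen bromide, Br
Why: SN2′ allylic substitution of the protonated alcohol by bromide with allylic transposition, giving the more stable trisubstituted alkene with the methyl group trans to the ester (Z).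

Step 3
Reactants: 4 ethyl (2Z)-2-(bromomethyl)but-2-enoate; 5 4-(benzyloxy)-3-methoxybenzaldehyde
Product: 8 (4R*,5S*)-5-[4-(benzyloxy)-3-methoxyphenyl]-4-methyl-3-methylideneoxolan-2-one (4,5-cis), via allylzinc bromide 6 (not isolated), via syn hydroxy ester 7 (not isolated)
Conditions: Zn dust (activated, 1.5 equiv), THF, 0 °C → rt; sat. aq. NH4Cl; then TsOH·H2O (5 mol %), CH2Cl2, rt
Reagents that add atoms: none
Why: Barbier-type carbonyl allylation (Dreiding–Schmidt reaction) in which the allylzinc adds through its γ-carbon via a chair Zimmerman–Traxler transition state with the methyl cis to CH2Zn (Z-crotyl type), giving the syn adduct and, after acid-catalysed lactonisation, the 4,5-cis lactone; any trans isomer is removed by chromatography and the benzylic centre is reset in step 8 in any case.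

Step 4
Reactants: 8 4,5-cis α-methylene lactone
Product: 9 (3S*,4R*,5S*)-5-[4-(benzyloxy)-3-methoxyphenyl]-3,4-dimethyloxolan-2-one (all-cis)
Conditions: H2 (3 atm), RhCl(PPh3)3 (5 mol %), PhH/EtOH (1:1), rt
Reagents that add atoms: none
Why: Homogeneous hydrogenation adds H2 syn to the exocyclic alkene from the face opposite the C4 methyl and C5 aryl groups, which sets the 3,4-cis dimethyl pair and leaves the benzyl ether and the benzylic lactone C–O bond intact.

Step 5
Reactants: 9 all-cis lactone
Product: 10 (3S*,4R*,5S*)-5-[4-(benzyloxy)-3-methoxyphenyl]-3,4-dimethyloxolan-2-ol (anomer mixture)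
Conditions: i-Bu2AlH (1.2 equiv), CH2Cl2, −78 °C; aq. KNaC4H4O6
Reagents that add atoms: none
Why: Partial reduction of a lactone to the lactol, where the aluminium hemiacetal is stable at −78 °C so no over-reduction or epimerisation occurs.

Step 6
Reactants: 11 4-bromo-2-methoxyphenol
Product: 12 1-(benzyloxy)-4-bromo-2-methoxybenzene
Conditions: BnBr, K2CO3, acetone, reflux
Reagents that add atoms: benzyl bromide, BrCc1ccccc1
Why: Williamson ether synthesis on the phenoxide.

Step 7
Reactants: 10 lactol; 12 1-(benzyloxy)-4-bromo-2-methoxybenzene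
Product: 14 (2S*,3R*,4S*)-1,4-bis[4-(benzyloxy)-3-methoxyphenyl]-2,3-dimethylbutane-1,4-diol (epimer mixture at C1), via aryl Grignard 13 (not isolated)
Conditions: 12, Mg turnings, THF, 40 °C; then 10 (3 equiv of 13 per lactol), THF, 0 °C → rt; sat. aq. NH4Cl
Reagents that add atoms: none
Why: Grignard addition to the ring-opened hydroxy aldehyde form of the lactol (the first equivalent deprotonates the OH); the new carbinol forms as an epimer mixture, which is acceptable because step 8 sets it.

Step 8
Reactants: 14 1,4-diol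
Product: 16 meso-(2R,3R,4S,5S)-2,5-bis[4-(benzyloxy)-3-methoxyphenyl]-3,4-dimethyloxolane (2,3-trans-3,4-cis-4,5-trans), via kinetic oxolane epimers 15 (not isolated)
Conditions: BF3·OEt2 (0.3 equiv), 4 Å MS, CH2Cl2, −78 → −20 °C; aq. NaHCO3
Reagents that add atoms: none
Why: SN1 dehydrative cyclisation through a p-alkoxybenzylic cation captured by the other hydroxyl, followed by reversible benzylic C–O ionisation that equilibrates C2 and C5 to the thermodynamic arrangement with each aryl trans to its neighbouring methyl, while the cis-dimethyl pair from step 4 is untouched, so the meso oxolane results.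

Step 9
Reactants: 16 meso bis(benzyl ether)
Product: 17 meso-4,4'-[(2R,3R,4S,5S)-3,4-dimethyloxolane-2,5-diyl]bis(2-methoxyphenol)
Conditions: H2 (1 atm), Pd/C (10 wt %), EtOAc/MeOH (1:1), rt
Reagents that add atoms: none
Why: Hydrogenolysis of both aryl benzyl ethers under neutral conditions, where the oxolane benzylic C–O bonds survive (they need acid to cleave).

Step 10
Reactants: 18 methyl (R)-lactate
Product: 19 (2R)-2-hydroxy-1-(morpholin-4-yl)propan-1-one
Conditions: morpholine (3 equiv), neat, 85 °C
Reagents that add atoms: morpholine, C1COCCN1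
Why: Ester aminolysis, which does not touch the stereocentre.

Step 11
Reactants: 19 (2R)-2-hydroxy-1-(morpholin-4-yl)propan-1-one
Product: 20 (2R)-2-[(tert-butyldimethylsilyl)oxy]-1-(morpholin-4-yl)propan-1-one
Conditions: TBSCl, imidazole, DMF, rt
Reagents that add atoms: tert-butyldimethylsilyl chloride, CC(C)(C)[Si](C)(C)Cl
Why: Silyl ether protection of the secondary alcohol so that the Grignard reagent in step 12 is not consumed.

Step 12
Reactants: 20 silyl-protected morpholine amide; 21 4-bromo-1,2-dimethoxybenzene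
Product: 23 (2R)-2-[(tert-butyldimethylsilyl)oxy]-1-(3,4-dimethoxyphenyl)propan-1-one, via veratryl Grignard 22 (not isolated)
Conditions: 21, Mg turnings, THF, 40 °C; then 20, THF, 0 °C; sat. aq. NH4Cl
Reagents that add atoms: none
Why: Grignard acylation of a morpholine amide (Weinreb-type ketone synthesis), where the stable tetrahedral magnesium adduct prevents over-addition and α-epimerisation.

Step 13
Reactants: 23 α-silyloxy ketone
Product: 24 (2R)-1-(3,4-dimethoxyphenyl)-2-hydroxypropan-1-one
Conditions: 48% aq. HF, MeCN, 0 °C → rt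
Reagents that add atoms: none
Why: Acidic fluoride desilylation, chosen because it avoids the basic conditions that could racemise the α-hydroxy ketone.

Step 14
Reactants: 24 (2R)-α-hydroxy ketone
Product: 25 (2R)-1-(3,4-dimethoxyphenyl)-1-oxopropan-2-yl 4-methylbenzenesulfonate
Conditions: TsCl, Et3N, DMAP (cat.), CH2Cl2, 0 °C
Reagents that add atoms: 4-methylbenzenesulfonyl chloride, Cc1ccc(S(=O)(=O)Cl)cc1
Why: O-sulfonylation with retention, giving an activated secondary electrophile for SN2 displacement.

Step 15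
Reactants: 17 meso bisphenol; 25 (R)-keto tosylate
Product: 26 (2S,2'S)-2,2'-{[(2R,3R,4S,5S)-3,4-dimethyloxolane-2,5-diyl]bis[(2-methoxy-4,1-phenylene)oxy]}bis[1-(3,4-dimethoxyphenyl)propan-1-one]
Conditions: Cs2CO3 (3 equiv), 25 (2.4 equiv), MeCN, rt
Reagents that add atoms: none
Why: Two-fold Williamson-type SN2 displacement of the α-keto tosylate by the phenoxides with clean inversion (R → S) at each arm; because the core is meso and the two arms are identical, only one product can form.

Step 16
Reactants: 26 bis(α-aryloxy ketone)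
Product: 27 (1R,2S,1'R,2'S)-2,2'-{[(2R,3R,4S,5S)-3,4-dimethyloxolane-2,5-diyl]bis[(2-methoxy-4,1-phenylene)oxy]}bis[1-(3,4-dimethoxyphenyl)propan-1-ol] (target)
Conditions: Zn(BH4)2 (pre-formed 0.15 M in Et2O, excess), THF/Et2O, −30 → 0 °C; sat. aq. NH4Cl
Reagents that add atoms: none
Why: Chelation-controlled (Cram-chelate) reduction, in which zinc bridges the ketone oxygen and the α-aryloxy oxygen and hydride enters from the face carrying H and not CH3, converting each (S)-α-aryloxy ketone into the (1R,2S) erythro (anti) alcohol.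

**Compound list**
1 | acetaldehyde | CC=O | starting material
2 | ethyl acrylate | C=CC(=O)OCC | starting material
3 | ethyl 3-hydroxy-2-methylidenebutanoate (racemic) | CCOC(=O)C(=C)C(C)O | intermediate
4 | ethyl (2Z)-2-(bromomethyl)but-2-enoate | CCOC(=O)/C(CBr)=C/C | intermediate
5 | 4-(benzyloxy)-3-methoxybenzaldehyde | COc1cc(C=O)ccc1OCc1ccccc1 | starting material
6 | [(2Z)-2-(ethoxycarbonyl)but-2-en-1-yl]zinc bromide (not isolated) | CCOC(=O)/C(C[Zn]Br)=C/C | intermediate
7 | ethyl (3R*,4S*)-4-[4-(benzyloxy)-3-methoxyphenyl]-4-hydroxy-3-methyl-2-methylidenebutanoate (syn, racemic, not isolated) | CCOC(=O)C(=C)[C@@H](C)[C@H](O)c1ccc(OCc2ccccc2)c(OC)c1 | intermediate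
8 | (4R*,5S*)-5-[4-(benzyloxy)-3-methoxyphenyl]-4-methyl-3-methylideneoxolan-2-one (4,5-cis, racemic) | C=C1C(=O)O[C@H](c2ccc(OCc3ccccc3)c(OC)c2)[C@@H]1C | intermediate
9 | (3S*,4R*,5S*)-5-[4-(benzyloxy)-3-methoxyphenyl]-3,4-dimethyloxolan-2-one (all-cis, racemic) | C[C@@H]1C(=O)O[C@H](c2ccc(OCc3ccccc3)c(OC)c2)[C@@H]1C | intermediate
10 | (3S*,4R*,5S*)-5-[4-(benzyloxy)-3-methoxyphenyl]-3,4-dimethyloxolan-2-ol (anomer mixture, racemic) | C[C@@H]1C(O)O[C@H](c2ccc(OCc3ccccc3)c(OC)c2)[C@@H]1C | intermediate
11 | 4-bromo-2-methoxyphenol | COc1cc(Br)ccc1O | starting material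
12 | 1-(benzyloxy)-4-bromo-2-methoxybenzene | COc1cc(Br)ccc1OCc1ccccc1 | intermediate
13 | [4-(benzyloxy)-3-methoxyphenyl]magnesium bromide (not isolated) | COc1cc([Mg]Br)ccc1OCc1ccccc1 | intermediate
14 | (2S*,3R*,4S*)-1,4-bis[4-(benzyloxy)-3-methoxyphenyl]-2,3-dimethylbutane-1,4-diol (C1 epimer mixture, racemic) | COc1cc(C(O)[C@@H](C)[C@@H](C)[C@H](O)c2ccc(OCc3ccccc3)c(OC)c2)ccc1OCc1ccccc1 | intermediate
15 | 2,5-bis[4-(benzyloxy)-3-methoxyphenyl]-3,4-cis-dimethyloxolane, kinetic mixture of C2/C5 epimers (not isolated) | COc1cc(C2OC(c3ccc(OCc4ccccc4)c(OC)c3)[C@H](C)[C@@H]2C)ccc1OCc1ccccc1 | intermediate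
16 | meso-(2R,3R,4S,5S)-2,5-bis[4-(benzyloxy)-3-methoxyphenyl]-3,4-dimethyloxolane (aryls cis to each other, methyls cis to each other, aryl trans to adjacent methyl) | COc1cc([C@H]2O[C@@H](c3ccc(OCc4ccccc4)c(OC)c3)[C@H](C)[C@@H]2C)ccc1OCc1ccccc1 | intermediate
17 | meso-4,4'-[(2R,3R,4S,5S)-3,4-dimethyloxolane-2,5-diyl]bis(2-methoxyphenol) | COc1cc([C@H]2O[C@@H](c3ccc(O)c(OC)c3)[C@H](C)[C@@H]2C)ccc1O | intermediate
18 | methyl (2R)-2-hydroxypropanoate (methyl (R)-lactate) | C[C@@H](O)C(=O)OC | starting material
19 | (2R)-2-hydroxy-1-(morpholin-4-yl)propan-1-one | C[C@@H](O)C(=O)N1CCOCC1 | intermediate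
20 | (2R)-2-[(tert-butyldimethylsilyl)oxy]-1-(morpholin-4-yl)propan-1-one | C[C@@H](O[Si](C)(C)C(C)(C)C)C(=O)N1CCOCC1 | intermediate
21 | 4-bromo-1,2-dimethoxybenzene | COc1ccc(Br)cc1OC | starting material
22 | (3,4-dimethoxyphenyl)magnesium bromide (not isolated) | COc1ccc([Mg]Br)cc1OC | intermediate
23 | (2R)-2-[(tert-butyldimethylsilyl)oxy]-1-(3,4-dimethoxyphenyl)propan-1-one | COc1ccc(C(=O)[C@@H](C)O[Si](C)(C)C(C)(C)C)cc1OC | intermediate
24 | (2R)-1-(3,4-dimethoxyphenyl)-2-hydroxypropan-1-one | COc1ccc(C(=O)[C@@H](C)O)cc1OC | intermediate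
25 | (2R)-1-(3,4-dimethoxyphenyl)-1-oxopropan-2-yl 4-methylbenzenesulfonate | COc1ccc(C(=O)[C@@H](C)OS(=O)(=O)c2ccc(C)cc2)cc1OC | intermediate
26 | (2S,2'S)-bis(α-aryloxy ketone) of the meso core (both arm carbons S) | COc1ccc(C(=O)[C@H](C)Oc2ccc([C@H]3O[C@@H](c4ccc(O[C@@H](C)C(=O)c5ccc(OC)c(OC)c5)c(OC)c4)[C@H](C)[C@@H]3C)cc2OC)cc1OC | intermediate
27 | CNP0116650.10: meso-type oxolane core with two (1R,2S)-erythro 1-(3,4-dimethoxyphenyl)-1-hydroxypropan-2-yl ethers | COc1ccc([C@@H](O)[C@H](C)Oc2ccc([C@H]3O[C@@H](c4ccc(O[C@@H](C)[C@H](O)c5ccc(OC)c(OC)c5)c(OC)c4)[C@H](C)[C@@H]3C)cc2OC)cc1OC | target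

**Totals**
Total step count: 16. Longest linear sequence: 10 steps (1, 2, 3, 4, 5, 7, 8, 9, 15, 16).

**Three steps most likely to fail**

Step 8 (ring closure with benzylic equilibration). The risks are incomplete equilibration, Friedel–Crafts closure of the benzylic cation onto the other aryl ring (aryltetralin), or loss of the cis-dimethyl relationship by elimination and re-protonation. The fallback sets out from lactone 9 and comes back at 16. Bromide 12 is converted with n-BuLi (THF, −78 °C) into [4-(benzyloxy)-3-methoxyphenyl]lithium F1, which adds to 9 to give the cyclic hemiketal F2. Reduction of F2 with Et3SiH and BF3·OEt2 in CH2Cl2 at −78 °C delivers hydride to the oxocarbenium ion from the face opposite all three substituents and gives the all-cis oxolane F3, a single meso isomer that can be purified. F3 is then epimerised at both benzylic carbons in a separate, monitored operation (BF3·OEt2 cat., CH2Cl2, −20 °C) to 16. This replaces C–O closure of a diol mixture by C–H delivery to a cyclic cation and separates ring formation from equilibration.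

Step 15 (two-fold SN2). The risk is base-induced epimerisation of the tosylate or of the α-aryloxy ketone product, or slow reaction of the hindered ortho-methoxy phenoxide. The fallback sets out from bisphenol 17 and hydroxy ketone 24 and comes back at 26. Compound 17 is coupled directly with 24 under Mitsunobu conditions (PPh3, DIAD, THF, 0 °C → rt), which forms the same ether with inversion under neutral, non-basic conditions and skips the tosylate. It makes no compound outside the list (F0).

Step 16 (two-fold chelation-controlled reduction). The risk is that the weakly basic aryl ether oxygen chelates zinc poorly, so that erythro selectivity at one or both arms is insufficient. The fallback sets out from 26 and comes back at 27. Compound 26 is reduced under non-chelating Felkin–Anh control with borohydride bound to Amberlite IRA-400 resin in MeOH, giving the bis-threo diol F4 with (1S,2S) arms. Both carbinols are then inverted by Mitsunobu esterification with 4-nitrobenzoic acid (PPh3, DIAD, THF, −20 °C → rt) to the bis(4-nitrobenzoate) F5 with (1R,2S) arms. Methanolysis of F5 (K2CO3, MeOH, rt) gives 27.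

Further compounds
F1 | step 8 | [4-(benzyloxy)-3-methoxyphenyl]lithium | COc1cc([Li])ccc1OCc1ccccc1
F2 | step 8 | (3S*,4R*,5S*)-2,5-bis[4-(benzyloxy)-3-methoxyphenyl]-3,4-dimethyloxolan-2-ol (hemiketal, C2 unspecified) | C[C@@H]1C(O)(c2ccc(OCc3ccccc3)c(OC)c2)O[C@H](c2ccc(OCc3ccccc3)c(OC)c2)[C@@H]1C
F3 | step 8 | meso all-cis 2,5-bis[4-(benzyloxy)-3-methoxyphenyl]-3,4-dimethyloxolane | COc1cc([C@H]2O[C@@H](c3ccc(OCc4ccccc4)c(OC)c3)[C@@H](C)[C@H]2C)ccc1OCc1ccccc1
F0 | step 15 | none | none
F4 | step 16 | bis-threo diol, (1S,2S) at both arms on the meso core | COc1ccc([C@H](O)[C@H](C)Oc2ccc([C@H]3O[C@@H](c4ccc(O[C@@H](C)[C@@H](O)c5ccc(OC)c(OC)c5)c(OC)c4)[C@H](C)[C@@H]3C)cc2OC)cc1OC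
F5 | step 16 | bis(4-nitrobenzoate) of 27, (1R,2S) at both arms | COc1ccc([C@@H](OC(=O)c6ccc(cc6)[N+](=O)[O-])[C@H](C)Oc2ccc([C@H]3O[C@@H](c4ccc(O[C@@H](C)[C@H](OC(=O)c6ccc(cc6)[N+](=O)[O-])c5ccc(OC)c(OC)c5)c(OC)c4)[C@H](C)[C@@H]3C)cc2OC)cc1OC
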